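**Retrosynthetic overview**

- Locants follow the acid chain (C1 ester carbon to C14) and coincide with the 1,2-dioxane locants (O1 on C6, O2 on C3). Enabling feature: C6 is a fully substituted ring carbon bound to peroxide oxygen O1 and to sp2 carbon C7, so it is a masked ethyl ketone. It lies four atoms from the C3 peroxide, so O1 reaches it through the six-membered ring O1–O2–C3–C4–C5–C6, and the ring-stabilised C6 cation can then take up the C7 alkenyl group.
- Last step: O1–C6 closure of the acyclic keto silyl peroxide 23 (the only ring, formed last), with C6–C7 bond formation in the same flask by alkenyl transfer from trifluoroborate 12; the new ring fixes the C6 configuration.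
- 23: C3–O2 by invertive displacement of the triflate of β-hydroxy ester 18 with H2O2; C3 by Noyori hydrogenation, C4 by Evans alkylation; the C6 ketone is carried as a methylidene group until ozonolysis.
- 12: C10 and the 11E alkene by Johnson–Claisen rearrangement of (3R,4E)-hept-4-en-3-ol (from a Sharpless kinetic resolution); the 7E alkene by zirconium-catalysed carboalumination/iodination of alkyne 7, then borylation.

Key step: step 14

Assumption: the acylated auxiliary 13 and the allylic bromide 14 are taken as catalogue reagents (each is otherwise one routine step from (4S)-4-benzyl-1,3-oxazolidin-2-one or from 2-methylidenebutan-1-ol).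

**Route**

Step 1
Reactants: 1 (2E)-pent-2-enal
Product: 2 (4E)-hept-4-en-3-ol (racemic)
Conditions: EtMgBr, THF, −78 to 0 °C; aq NH4Cl
Reagents that add atoms: ethylmagnesium bromide, CC[Mg]Br
Why: Grignard 1,2-addition to the enal carbonyl should give the racemic secondary allylic alcohol with the E alkene untouched.

Step 2
Reactants: 2 (4E)-hept-4-en-3-ol (racemic)
Product: 3 (3R,4E)-hept-4-en-3-ol
Conditions: Ti(OiPr)4 (0.2 equiv), L-(+)-diisopropyl tartrate (0.25 equiv), t-BuOOH (0.6 equiv), 4 Å molecular sieves, CH2Cl2, −20 °C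
Reagents that add atoms: none
Why: Sharpless kinetic resolution, in which the L-(+)-tartrate catalyst epoxidizes the S alcohol much faster, so that the R alcohol should be recovered in high enantiomeric purity at slightly more than half conversion.

Step 3
Reactants: 3 (3R,4E)-hept-4-en-3-ol
Product: 5 ethyl (3R,4E)-3-ethylhept-4-enoate, via ketene acetal 4 (not isolated)
Conditions: MeC(OEt)3 (5 equiv), EtCO2H (cat.), 140 °C, removal of EtOH
Reagents that add atoms: triethyl orthoacetate, CCOC(C)(OCC)OCC
Why: Johnson–Claisen [3,3]-sigmatropic rearrangement through a chair transition state with the carbinol ethyl group equatorial should transfer the C–O stereocenter suprafacially to the new C–C stereocenter (R to R, C10 of the target) and form the E alkene.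

Step 4
Reactants: 5 ethyl (3R,4E)-3-ethylhept-4-enoate
Product: 6 (3R,4E)-3-ethylhept-4-enal
Conditions: i-Bu2AlH (1.05 equiv), CH2Cl2, −78 °C; aq potassium sodium tartrate
Reagents that add atoms: none
Why: Partial ester reduction with i-Bu2AlH at low temperature stops at the aluminium hemiacetal, which should release the aldehyde on work-up, and the stereocenter is β to the carbonyl and cannot epimerize.

Step 5
Reactants: 6 (3R,4E)-3-ethylhept-4-enal
Product: 7 (4R,5E)-4-ethyloct-5-en-1-yne
Conditions: MeC(O)C(N2)P(O)(OMe)2, K2CO3, MeOH, 0 °C to rt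
Reagents that add atoms: dimethyl (1-diazo-2-oxopropyl)phosphonate, COP(=O)(OC)C(=[N+]=[N-])C(C)=O
Why: Seyferth–Gilbert homologation in the Ohira–Bestmann variant should convert the aldehyde into the terminal alkyne under mild base without touching the alkene or the stereocenter.

Step 6
Reactants: 7 (4R,5E)-4-ethyloct-5-en-1-yne
Product: 9 (1E,4R,5E)-4-ethyl-1-iodo-2-methylocta-1,5-diene, via alkenylalane 8 (not isolated)
Conditions: Me3Al (2.5 equiv), Cp2ZrCl2 (0.25 equiv), CH2Cl2, 0 °C to rt; then I2, THF, −30 °C
Reagents that add atoms: trimethylaluminium, C[Al](C)C; iodine, II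
Why: Negishi zirconium-catalysed carboalumination adds methyl and aluminium syn across the terminal alkyne with methyl at the internal carbon, and iodinolysis of the alkenyl–aluminium bond with retention should give the E trisubstituted vinyl iodide while the internal alkene stays inert.

Step 7
Reactants: 9 (1E,4R,5E)-4-ethyl-1-iodo-2-methylocta-1,5-diene
Product: 12 potassium trifluoro[(1E,4R,5E)-4-ethyl-2-methylocta-1,5-dien-1-yl]borate, via alkenyllithium 10 (not isolated), via lithium alkenyltrimethoxyborate 11 (not isolated)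
Conditions: t-BuLi (2.1 equiv), Et2O, −78 °C; B(OMe)3, −78 °C to rt; then aq KHF2, MeOH, rt
Reagents that add atoms: trimethyl borate, COB(OC)OC; potassium hydrogen difluoride, [K+].[F-].F
Why: Iodine–lithium exchange with retention of alkene geometry, borylation of the alkenyllithium and fluoride exchange with KHF2 should give the bench-stable alkenyltrifluoroborate.

Step 8
Reactants: 13 (4S)-4-benzyl-3-butanoyl-1,3-oxazolidin-2-one, 14 2-(bromomethyl)but-1-ene
Product: 16 (4S)-4-benzyl-3-[(2R)-2-ethyl-4-methylidenehexanoyl]-1,3-oxazolidin-2-one, via sodium enolate 15 (not isolated)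
Conditions: NaN(SiMe3)2, THF, −78 °C; then 14 (3 equiv), −78 to −45 °C
Reagents that add atoms: none
Why: Evans asymmetric alkylation, in which the chelated sodium Z-enolate should be alkylated by the reactive allylic bromide on the face opposite the benzyl group, setting the R configuration of the α-carbon (C4 of the target).

Step 9
Reactants: 16 (4S)-4-benzyl-3-[(2R)-2-ethyl-4-methylidenehexanoyl]-1,3-oxazolidin-2-one
Product: 17 methyl (4R)-4-ethyl-6-methylidene-3-oxooctanoate
Conditions: MeOAc, LiN(iPr)2, THF, −78 °C; then 16, −78 to −40 °C; aq NH4Cl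
Reagents that add atoms: methyl acetate, CC(=O)OC
Why: Claisen-type acyl transfer, in which the lithium enolate of methyl acetate attacks the exocyclic imide carbonyl and expels the oxazolidinone, the product being held as its enolate and the α-branched imide being slow to enolize, so that the C4 stereocenter should be kept.

Step 10
Reactants: 17 methyl (4R)-4-ethyl-6-methylidene-3-oxooctanoate
Product: 18 methyl (3R,4R)-4-ethyl-3-hydroxy-6-methylideneoctanoate
Conditions: H2 (4 atm), RuCl2[(S)-BINAP] (1 mol %), MeOH, HCl (trace), 50 °C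
Reagents that add atoms: none
Why: Noyori asymmetric hydrogenation of the β-keto ester under catalyst control, in which the (S)-BINAP complex of divalent ruthenium should deliver the 3R carbinol as it does for other branched β-keto esters, while the isolated 1,1-disubstituted alkene is not a substrate for this catalyst.

Step 11
Reactants: 18 methyl (3R,4R)-4-ethyl-3-hydroxy-6-methylideneoctanoate
Product: 20 methyl (3S,4R)-4-ethyl-3-hydroperoxy-6-methylideneoctanoate, via triflate 19 (not isolated)
Conditions: Tf2O, 2,6-di-tert-butyl-4-methylpyridine, CH2Cl2, −78 °C; then anhydrous H2O2 in Et2O (10 equiv), −78 to −20 °C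
Reagents that add atoms: hydrogen peroxide, OO
Why: SN2 displacement of a secondary sulfonate by hydrogen peroxide should convert 3R into 3S with inversion, the hindered pyridine acting only as acid scavenger, the β-ester retarding ionization, and the only other group near C3 being a weakly nucleophilic alkene.

Step 12
Reactants: 20 methyl (3S,4R)-4-ethyl-3-hydroperoxy-6-methylideneoctanoate
Product: 21 methyl (3S,4R)-4-ethyl-6-methylidene-3-[(triethylsilyl)peroxy]octanoate
Conditions: Et3SiCl, imidazole, DMF, 0 °C
Reagents that add atoms: chlorotriethylsilane, CC[Si](Cl)(CC)CC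
Why: O-silylation of the hydroperoxide should give a triethylsilyl peroxide of the kind formed in Mukaiyama–Isayama peroxidation, which is stable to ozone and cannot add to the ketone made in the next step.

Step 13
Reactants: 21 methyl (3S,4R)-4-ethyl-6-methylidene-3-[(triethylsilyl)peroxy]octanoate
Product: 23 methyl (3S,4R)-4-ethyl-6-oxo-3-[(triethylsilyl)peroxy]octanoate, via ozonide 22 (not isolated)
Conditions: O3, CH2Cl2, −78 °C; then Me2S, −78 °C to rt
Reagents that add atoms: ozone, [O-][O+]=O
Why: Ozonolysis of the only alkene with reductive work-up should unveil the C6 ethyl ketone, the silyl peroxide and the ester being inert to ozone and to dimethyl sulfide.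

Step 14
Reactants: 23 methyl (3S,4R)-4-ethyl-6-oxo-3-[(triethylsilyl)peroxy]octanoate, 12 potassium trifluoro[(1E,4R,5E)-4-ethyl-2-methylocta-1,5-dien-1-yl]borate
Product: 26 methyl 2-[(3S,4R,6S)-4,6-diethyl-6-[(1E,4R,5E)-4-ethyl-2-methylocta-1,5-dien-1-yl]-1,2-dioxan-3-yl]acetate, via silyl peroxyketal 24 (not isolated), via peroxycarbenium ion 25 (not isolated)
Conditions: Me3SiOTf (0.1 equiv), CH2Cl2, −78 °C; then 12 (1.5 equiv), BF3·OEt2 (2 equiv), MeCN/CH2Cl2, −78 to −30 °C; aq NaHCO3
Reagents that add atoms: none
Why: Proposed new method: Me3SiOTf activates the C6 ketone, the silylated peroxide oxygen O1 adds to it in a 6-exo-trig closure that forms the O1–C6 bond and the 1,2-dioxane ring, and the triethylsilyl group passes to the former carbonyl oxygen to give silyl peroxyketal 24; BF3·OEt2 then turns 12 into the alkenyldifluoroborane, which abstracts the silyloxy group to leave the ring peroxycarbenium ion 25 (C6=O1+) and hands its alkenyl group to C6 by ipso substitution, the β-boron-stabilised cation collapsing with retention of the 7E geometry. The closest known reaction types are the Lewis acid-mediated substitution of cyclic peroxyketals by π-nucleophiles through peroxycarbenium ions, the BF3-mediated coupling of potassium alkenyltrifluoroborates with oxocarbenium ions from acetals, and the silyl ether/ketone cyclisation–allylation to 2,2,6-substituted tetrahydropyrans; what is new is their union on a silyl peroxide and a ketone-derived center. The C6 stereocenter is controlled by the ring formed an instant earlier: 25 should adopt the half-chair with the C3 CH2CO2Me and C4 ethyl groups pseudo-equatorial, and the alkenyl group should enter along the axial, chair-forming trajectory, which places it trans to the C4 ethyl group and cis to the C3 substituent (6S), both ring substituents favouring the same face. The step needs chemoselective ionization at C6 (the ester is not ionized and the C3–O2 bond, flanked by the ester, is slow to ionize), facial selectivity (secured as above) and survival of the tertiary allylic C6–O1 bond of the product, for which the borate is added only after ring closure, the temperature is kept at or below −30 °C and the mixture is quenched cold.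

**Compound list**

1 | (2E)-pent-2-enal | CC/C=C/C=O | starting material
2 | (4E)-hept-4-en-3-ol (racemic) | CCC(O)/C=C/CC | intermediate
3 | (3R,4E)-hept-4-en-3-ol | CC[C@@H](O)/C=C/CC | intermediate
4 | (3R,4E)-3-[(1-ethoxyethenyl)oxy]hept-4-ene (ketene acetal) | CC[C@@H](OC(=C)OCC)/C=C/CC | intermediate
5 | ethyl (3R,4E)-3-ethylhept-4-enoate | CC/C=C/[C@H](CC)CC(=O)OCC | intermediate
6 | (3R,4E)-3-ethylhept-4-enal | CC/C=C/[C@H](CC)CC=O | intermediate
7 | (4R,5E)-4-ethyloct-5-en-1-yne | CC/C=C/[C@H](CC)CC#C | intermediate
8 | [(1E,4R,5E)-4-ethyl-2-methylocta-1,5-dien-1-yl]dimethylalane | CC/C=C/[C@H](CC)C/C(C)=C/[Al](C)C | intermediate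
9 | (1E,4R,5E)-4-ethyl-1-iodo-2-methylocta-1,5-diene | CC/C=C/[C@H](CC)C/C(C)=C/I | intermediate
10 | [(1E,4R,5E)-4-ethyl-2-methylocta-1,5-dien-1-yl]lithium | CC/C=C/[C@H](CC)C/C(C)=C/[Li] | intermediate
11 | lithium [(1E,4R,5E)-4-ethyl-2-methylocta-1,5-dien-1-yl]trimethoxyborate | CC/C=C/[C@H](CC)C/C(C)=C/[B-](OC)(OC)OC.[Li+] | intermediate
12 | potassium trifluoro[(1E,4R,5E)-4-ethyl-2-methylocta-1,5-dien-1-yl]borate | CC/C=C/[C@H](CC)C/C(C)=C/[B-](F)(F)F.[K+] | intermediate
13 | (4S)-4-benzyl-3-butanoyl-1,3-oxazolidin-2-one | CCCC(=O)N1[C@@H](Cc2ccccc2)COC1=O | starting material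
14 | 2-(bromomethyl)but-1-ene | CCC(=C)CBr | starting material
15 | sodium (1Z)-1-[(4S)-4-benzyl-2-oxo-1,3-oxazolidin-3-yl]but-1-en-1-olate | CC/C=C(\[O-])N1[C@@H](Cc2ccccc2)COC1=O.[Na+] | intermediate
16 | (4S)-4-benzyl-3-[(2R)-2-ethyl-4-methylidenehexanoyl]-1,3-oxazolidin-2-one | CCC(=C)C[C@@H](CC)C(=O)N1[C@@H](Cc2ccccc2)COC1=O | intermediate
17 | methyl (4R)-4-ethyl-6-methylidene-3-oxooctanoate | CCC(=C)C[C@@H](CC)C(=O)CC(=O)OC | intermediate
18 | methyl (3R,4R)-4-ethyl-3-hydroxy-6-methylideneoctanoate | CCC(=C)C[C@@H](CC)[C@H](O)CC(=O)OC | intermediate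
19 | methyl (3R,4R)-4-ethyl-6-methylidene-3-[(trifluoromethanesulfonyl)oxy]octanoate | CCC(=C)C[C@@H](CC)[C@H](OS(=O)(=O)C(F)(F)F)CC(=O)OC | intermediate
20 | methyl (3S,4R)-4-ethyl-3-hydroperoxy-6-methylideneoctanoate | CCC(=C)C[C@@H](CC)[C@H](CC(=O)OC)OO | intermediate
21 | methyl (3S,4R)-4-ethyl-6-methylidene-3-[(triethylsilyl)peroxy]octanoate | CCC(=C)C[C@@H](CC)[C@H](CC(=O)OC)OO[Si](CC)(CC)CC | intermediate
22 | methyl (3S,4R)-4-ethyl-5-(3-ethyl-1,2,4-trioxolan-3-yl)-3-[(triethylsilyl)peroxy]pentanoate (ozonide) | CCC1(C[C@@H](CC)[C@H](CC(=O)OC)OO[Si](CC)(CC)CC)OCOO1 | intermediate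
23 | methyl (3S,4R)-4-ethyl-6-oxo-3-[(triethylsilyl)peroxy]octanoate | CCC(=O)C[C@@H](CC)[C@H](CC(=O)OC)OO[Si](CC)(CC)CC | intermediate
24 | methyl 2-[(3S,4R)-4,6-diethyl-6-[(triethylsilyl)oxy]-1,2-dioxan-3-yl]acetate | CCC1(O[Si](CC)(CC)CC)C[C@@H](CC)[C@H](CC(=O)OC)OO1 | intermediate
25 | (3S,4R)-4,6-diethyl-3-(2-methoxy-2-oxoethyl)-4,5-dihydro-3H-1,2-dioxin-1-ium (peroxycarbenium ion) | CCC1=[O+]O[C@@H](CC(=O)OC)[C@H](CC)C1 | intermediate
26 | methyl 2-[(3S,4R,6S)-4,6-diethyl-6-[(1E,4R,5E)-4-ethyl-2-methylocta-1,5-dien-1-yl]-1,2-dioxan-3-yl]acetate | CC/C=C/[C@H](CC)C/C(C)=C/[C@]1(CC)C[C@@H](CC)[C@H](CC(=O)OC)OO1 | target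

**Step count and risks**

Total steps: 14. Longest linear sequence: 8 steps (steps 1 to 7, then step 14).

Steps most likely to fail:

1. Step 14 (the proposed new method). What may go wrong: heterolysis of the O–O bond of the peroxyketal (Criegee-type fragmentation), loss of a proton from the peroxycarbenium ion to an enol peroxide, slow transfer of the hindered alkenyl group, or re-ionization of the tertiary allylic C6–O1 bond of the product with loss of the C6 configuration. The fallback uses known chemistry, sets out from 18 and 9 and returns at 26. Compound 18 is silylated (t-BuMe2SiOTf, 2,6-lutidine) to silyl ether F1, and ozonolysis (O3; Me2S) gives ketone F2. Addition of alkenyllithium 10 (from 9 and t-BuLi; CeCl3, THF, −78 °C) with an Ac2O quench gives tertiary allylic acetate F3 as both C6 epimers, and HF·pyridine frees alcohol F4. Triflation (Tf2O, 2,6-di-tert-butyl-4-methylpyridine) to triflate F5 and displacement with H2O2 as in step 11 give hydroperoxide F6. A catalytic Lewis acid (BF3·OEt2, CH2Cl2, −40 °C) then ionizes the tertiary allylic acetate, and the hydroperoxide captures the allyl cation at C6 in a 6-exo closure of the same O1–C6 bond, the classical acid-promoted alkylation of a hydroperoxide by a tertiary carbocation. This should give 26 together with its C6 epimer, to be separated by chromatography, so the stereocontrol of the main route is traded for certainty of bond formation.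

2. Step 11. What may go wrong: β-elimination of the triflate to the conjugated ester, participation of the methylidene π bond at the ionizing C3 center, or a second alkylation of the hydroperoxide to a dialkyl peroxide. The fallback runs from 16 back to 23 and keeps the ester out of the substitution. LiBH4 cleaves the auxiliary from 16 to give alcohol F7, and Dess–Martin oxidation gives aldehyde F8. Brown allylation with (+)-Ipc2B(allyl), made from (−)-α-pinene, sets the 4R carbinol of homoallylic alcohol F9 under reagent control. Triflation to triflate F10 and displacement with H2O2 give hydroperoxide F11 with inversion, and Et3SiCl/imidazole gives silyl peroxide F12. Ozonolysis of both alkenes (O3; Me2S) gives keto aldehyde F13, Pinnick oxidation (NaClO2, NaH2PO4, 2-methylbut-2-ene) gives acid F14, and Me3SiCHN2 gives 23.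

3. Step 9. What may go wrong: attack of the ester enolate on the ring carbonyl with opening of the oxazolidinone, or proton transfer to the enolate with loss of the C4 configuration. The fallback runs from 16 back to 17 in two stages. LiOH/H2O2 (THF/H2O, 0 °C; Na2SO3) removes the auxiliary to give acid F15, and carbonyldiimidazole gives acyl imidazolide F16. Magnesium bis(methyl malonate), Mg(O2CCH2CO2Me)2, then effects the decarboxylative Claisen (Masamune) homologation to 17.

Further compounds
F1 | step 14 | methyl (3R,4R)-3-[(tert-butyldimethylsilyl)oxy]-4-ethyl-6-methylideneoctanoate | CCC(=C)C[C@@H](CC)[C@H](O[Si](C)(C)C(C)(C)C)CC(=O)OC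
F2 | step 14 | methyl (3R,4R)-3-[(tert-butyldimethylsilyl)oxy]-4-ethyl-6-oxooctanoate | CCC(=O)C[C@@H](CC)[C@H](O[Si](C)(C)C(C)(C)C)CC(=O)OC
F3 | step 14 | methyl (3R,4R,7E,10R,11E)-6-acetoxy-3-[(tert-butyldimethylsilyl)oxy]-4,6,10-triethyl-8-methyltetradeca-7,11-dienoate (both C6 epimers) | CC/C=C/[C@H](CC)C/C(C)=C/C(CC)(OC(C)=O)C[C@@H](CC)[C@H](O[Si](C)(C)C(C)(C)C)CC(=O)OC
F4 | step 14 | methyl (3R,4R,7E,10R,11E)-6-acetoxy-4,6,10-triethyl-3-hydroxy-8-methyltetradeca-7,11-dienoate | CC/C=C/[C@H](CC)C/C(C)=C/C(CC)(OC(C)=O)C[C@@H](CC)[C@H](O)CC(=O)OC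
F5 | step 14 | methyl (3R,4R,7E,10R,11E)-6-acetoxy-4,6,10-triethyl-8-methyl-3-[(trifluoromethanesulfonyl)oxy]tetradeca-7,11-dienoate | CC/C=C/[C@H](CC)C/C(C)=C/C(CC)(OC(C)=O)C[C@@H](CC)[C@H](OS(=O)(=O)C(F)(F)F)CC(=O)OC
F6 | step 14 | methyl (3S,4R,7E,10R,11E)-6-acetoxy-4,6,10-triethyl-3-hydroperoxy-8-methyltetradeca-7,11-dienoate | CC/C=C/[C@H](CC)C/C(C)=C/C(CC)(OC(C)=O)C[C@@H](CC)[C@H](CC(=O)OC)OO
F7 | step 11 | (2R)-2-ethyl-4-methylidenehexan-1-ol | CCC(=C)C[C@@H](CC)CO
F8 | step 11 | (2R)-2-ethyl-4-methylidenehexanal | CCC(=C)C[C@@H](CC)C=O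
F9 | step 11 | (4R,5R)-5-ethyl-7-methylidenenon-1-en-4-ol | CCC(=C)C[C@@H](CC)[C@H](O)CC=C
F10 | step 11 | (4R,5R)-5-ethyl-7-methylidenenon-1-en-4-yl trifluoromethanesulfonate | CCC(=C)C[C@@H](CC)[C@H](OS(=O)(=O)C(F)(F)F)CC=C
F11 | step 11 | (4S,5R)-5-ethyl-4-hydroperoxy-7-methylidenenon-1-ene | CCC(=C)C[C@@H](CC)[C@H](CC=C)OO
F12 | step 11 | triethyl{[(4S,5R)-5-ethyl-7-methylidenenon-1-en-4-yl]peroxy}silane | CCC(=C)C[C@@H](CC)[C@H](CC=C)OO[Si](CC)(CC)CC
F13 | step 11 | (3S,4R)-4-ethyl-6-oxo-3-[(triethylsilyl)peroxy]octanal | CCC(=O)C[C@@H](CC)[C@H](CC=O)OO[Si](CC)(CC)CC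
F14 | step 11 | (3S,4R)-4-ethyl-6-oxo-3-[(triethylsilyl)peroxy]octanoic acid | CCC(=O)C[C@@H](CC)[C@H](CC(=O)O)OO[Si](CC)(CC)CC
F15 | step 9 | (2R)-2-ethyl-4-methylidenehexanoic acid | CCC(=C)C[C@@H](CC)C(=O)O
F16 | step 9 | (2R)-2-ethyl-1-(1H-imidazol-1-yl)-4-methylidenehexan-1-one | CCC(=C)C[C@@H](CC)C(=O)n1ccnc1
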